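**Plan**

- Retrosynthetic cuts: the C15 stearate ester; C8=C17 (methylenation); C7–C8 of ring B (a C7 organosamarium acylated by a C8 ester); C5–C6 and C4–C18 (vinylcopper addition to a ring A enoate, then enolate methylation); C9–C11 (ester enolate alkylation); C4–C19 (carbonylation); C10–C20 (asymmetric methyl addition).
- Forward order: ring A is built first from 3-ethoxycyclohexenone and ethyl acetate. The C11–C15 chain, shortened by one carbon from (S)-citronellol, is joined at C9. The key step then adds C6/C7 and C18. Ring B closes last at C7–C8, followed by methylenation, stearoylation and release of the C19 acid.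
- Stereochemistry: C13 comes from (S)-citronellol; C10 from a copper/phosphoramidite-catalysed Me3Al addition; C5 and C4 from C10 by substrate control in the key step; C9 from base equilibration of the C8 ketone.
- Enabling feature: C4, C5 and C10 are adjacent on ring A and C19 sits on C4, so a cyclohex-1-enecarboxylate that already holds C10 takes a nucleophile at C5 (β) and an electrophile at C4 (α).

Key step: step 9

Remark: labdane numbering is used (C1–C10 decalin, C11–C16 side chain, C17 exocyclic methylene, C18 and C19 on C4, C20 on C10). C19 is carried as a tert-butyl ester and C8 as an ethyl ester so that the ring B acylation can only occur at C8, and C9 is carried as both epimers until step 13.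

**Route**

Step 1
Reactants: 1 3-ethoxycyclohex-2-en-1-one; 2 ethyl acetate
Product: 5 ethyl 2-(3-oxocyclohex-1-en-1-yl)acetate, via ethyl lithioacetate 3 (not isolated), via lithium alkoxide 1,2-adduct 4 (not isolated)
Conditions: LiN(iPr)2, THF, −78 °C; add 1; then 2 M HCl, rt
Reagents that add atoms: water (O)
Why: Stork–Danheiser alkylative carbonyl transposition, in which the ester enolate adds 1,2 to the vinylogous ester and aqueous acid hydrolyses the enol ether and dehydrates the β-hydroxy ketone to the 3-substituted enone; no stereocentre is formed.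

Step 2
Reactants: 5 ethyl 2-(3-oxocyclohex-1-en-1-yl)acetate
Product: 8 ethyl 2-[(1R)-1-methyl-3-(trifluoromethanesulfonyloxy)cyclohex-2-en-1-yl]acetate, via dimethylaluminium enolate 6 (not isolated), via lithium trimethylaluminate enolate 7 (not isolated)
Conditions: Me3Al, Cu(O2CC4H3S) (copper thiophene-2-carboxylate, 2 mol%), chiral phosphoramidite L* (2,2'-biphenol-derived, from bis[1-(2-naphthyl)ethyl]amine, 4 mol%, enantiomer that gives (R)-8), Et2O, −30 °C; then THF, MeLi (1 equiv per Al), PhNTf2, −30 °C → rt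
Reagents that add atoms: trimethylaluminium (C[Al](C)C); N-phenylbis(trifluoromethanesulfonimide) (O=S(=O)(N(c1ccccc1)S(=O)(=O)C(F)(F)F)C(F)(F)F)
Why: Copper-catalysed asymmetric conjugate addition of Me3Al to a 3-substituted cyclohexenone should create the C10 quaternary centre under catalyst control, and the regiodefined aluminium enolate, activated as its lithium aluminate, should be O-sulfonylated by PhNTf2 so that the double bond is fixed toward C5.

Step 3
Reactants: 8 ethyl 2-[(1R)-1-methyl-3-(trifluoromethanesulfonyloxy)cyclohex-2-en-1-yl]acetate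
Product: 10 (3R)-3-(2-ethoxy-2-oxoethyl)-3-methylcyclohex-1-ene-1-carboxylic acid, via mixed acetic anhydride 9 (not isolated)
Conditions: Pd(OAc)2 (5 mol%), dppf (10 mol%), KOAc, CO (1 atm), DMF, 60 °C; aqueous acidic work-up
Reagents that add atoms: carbon monoxide ([C-]#[O+]); potassium acetate (CC(=O)[O-].[K+]); water (O)
Why: Palladium-catalysed hydroxycarbonylation of an enol triflate (oxidative addition to zerovalent palladium, CO insertion, capture of the acylpalladium by acetate, hydrolysis of the mixed anhydride) should place C19 on C4 without touching C10.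

Step 4
Reactants: 10 (3R)-3-(2-ethoxy-2-oxoethyl)-3-methylcyclohex-1-ene-1-carboxylic acid
Product: 11 tert-butyl (3R)-3-(2-ethoxy-2-oxoethyl)-3-methylcyclohex-1-ene-1-carboxylate
Conditions: tert-butyl 2,2,2-trichloroacetimidate, BF3·OEt2 (cat.), cyclohexane/CH2Cl2, rt
Reagents that add atoms: tert-butyl 2,2,2-trichloroacetimidate (CC(C)(C)OC(=N)C(Cl)(Cl)Cl)
Why: Acid-catalysed O-tert-butylation of the carboxylic acid by the trichloroacetimidate should give the tert-butyl enoate, whose bulk later keeps C19 out of the ring B acylation; no stereocentre is affected.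

Step 5
Reactants: 12 (S)-citronellol
Product: 13 {[(3S)-3,7-dimethyloct-6-en-1-yl]oxy}tri(propan-2-yl)silane
Conditions: iPr3SiCl, imidazole, DMF, rt
Reagents that add atoms: chlorotri(propan-2-yl)silane (CC(C)[Si](Cl)(C(C)C)C(C)C)
Why: Standard silylation of a primary alcohol; the triisopropylsilyl ether is chosen because it should survive permanganate/periodate, radical iodination, low-temperature fluoride and alkoxide base.

Step 6
Reactants: 13 {[(3S)-3,7-dimethyloct-6-en-1-yl]oxy}tri(propan-2-yl)silane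
Product: 14 (4S)-4-methyl-6-{[tri(propan-2-yl)silyl]oxy}hexanoic acid
Conditions: NaIO4, KMnO4 (cat.), K2CO3, t-BuOH/H2O, rt
Reagents that add atoms: sodium periodate ([Na+].[O-]I(=O)(=O)=O); potassium permanganate ([K+].[O-][Mn](=O)(=O)=O); water (O)
Why: Lemieux–von Rudloff oxidative cleavage of the trisubstituted alkene should give the acid directly and leaves the remote C13 stereocentre untouched.

Step 7
Reactants: 14 (4S)-4-methyl-6-{[tri(propan-2-yl)silyl]oxy}hexanoic acid
Product: 15 {[(3R)-5-iodo-3-methylpentyl]oxy}tri(propan-2-yl)silane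
Conditions: PhI(OAc)2, I2, cyclohexane, hν (tungsten lamp), reflux
Reagents that add atoms: iodine (II)
Why: Hunsdiecker-type iododecarboxylation (photolysis of the acyl hypoiodite, loss of CO2, iodine capture by the primary radical) should shorten the chain by one carbon to the C11–C15 iodide; C13 is not involved, and its descriptor changes only through the priority rules.

Step 8
Reactants: 11 tert-butyl (3R)-3-(2-ethoxy-2-oxoethyl)-3-methylcyclohex-1-ene-1-carboxylate; 15 {[(3R)-5-iodo-3-methylpentyl]oxy}tri(propan-2-yl)silane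
Product: 17 tert-butyl (3S)-3-[(2RS,5S)-1-ethoxy-5-methyl-1-oxo-7-{[tri(propan-2-yl)silyl]oxy}heptan-2-yl]-3-methylcyclohex-1-ene-1-carboxylate (C9 epimers), via lithium ester enolate 16 (not isolated)
Conditions: LiN(iPr)2, THF, −78 °C; DMPU; 15, −78 → −20 °C
Reagents that add atoms: none
Why: Alkylation of the lithium enolate of the ethyl ester with a primary iodide should form C9–C11; no facial control is expected next to the quaternary C10, so both C9 epimers are carried on and C9 is settled in step 13.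

Step 9
Reactants: 17 tert-butyl (3S)-3-[(2RS,5S)-1-ethoxy-5-methyl-1-oxo-7-{[tri(propan-2-yl)silyl]oxy}heptan-2-yl]-3-methylcyclohex-1-ene-1-carboxylate (C9 epimers); 18 vinylmagnesium bromide; 19 iodomethane
Product: 22 tert-butyl (1S,2R,3S)-2-ethenyl-3-[(2RS,5S)-1-ethoxy-5-methyl-1-oxo-7-{[tri(propan-2-yl)silyl]oxy}heptan-2-yl]-1,3-dimethylcyclohexane-1-carboxylate (C9 epimers), via silyl ketene acetal 20 (not isolated), via tetrabutylammonium enolate 21 (not isolated)
Conditions: 18, CuBr·SMe2 (20 mol%), Me3SiCl, HMPA, THF, −78 → −40 °C; Et3N/pentane, filtration of magnesium salts, concentration; then 19 (excess), Bu4N[Ph3SiF2], THF, −78 → 0 °C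
Reagents that add atoms: vinylmagnesium bromide 18 (C=C[Mg]Br); iodomethane 19 (CI)
Why: A magnesium vinylcuprate formed from 18 and catalytic CuBr·SMe2 forms a π-complex with the Me3SiCl-activated enoate, transfers the vinyl group to C5 through a trivalent copper intermediate and leaves the enolate as silyl ketene acetal 20; fluoride from Bu4N[Ph3SiF2] then releases the naked ester enolate 21 in the presence of excess 19, which methylates C4. The closest known reaction type is the chlorosilane-accelerated, copper-catalysed conjugate addition of Grignard reagents to cyclohex-1-enecarboxylates combined with fluoride-mediated C-alkylation of the silyl enolate (a three-component coupling); no ring closes. C5 is controlled by C10: the vinyl group should enter on the face of the half-chair anti to the branched C9 substituent and syn to the small C20 methyl, so C6 and C9 end trans, as the trans ring fusion requires. C4 is controlled by C5 and C10: allylic strain with the enolate oxygens holds the new vinyl group pseudoaxial and iodomethane should attack the opposite face, which is also remote from the C20 methyl, so C18 enters α and the tert-butoxycarbonyl group ends β, cis to C20. The step needs 1,4- over 1,2-addition (secured by copper and the hindered tert-butyl ester), two anti-selective additions (secured by the size difference between Me and CH(R)CO2Et at C10 and by the C5 vinyl group) and C-methylation ahead of proton transfer from C9–H (secured by releasing 21 slowly into excess 19 at low temperature).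

Step 10
Reactants: 22 tert-butyl (1S,2R,3S)-2-ethenyl-3-[(2RS,5S)-1-ethoxy-5-methyl-1-oxo-7-{[tri(propan-2-yl)silyl]oxy}heptan-2-yl]-1,3-dimethylcyclohexane-1-carboxylate (C9 epimers)
Product: 24 tert-butyl (1S,2R,3S)-3-[(2RS,5S)-1-ethoxy-5-methyl-1-oxo-7-{[tri(propan-2-yl)silyl]oxy}heptan-2-yl]-2-(2-hydroxyethyl)-1,3-dimethylcyclohexane-1-carboxylate (C9 epimers), via B-alkyl-9-BBN adduct 23 (not isolated)
Conditions: 9-BBN, THF, rt → 50 °C; then aq NaOAc, 30% H2O2, 0 °C → rt
Reagents that add atoms: hydrogen peroxide (OO)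
Why: Anti-Markovnikov hydroboration of the only alkene with 9-BBN and buffered peroxide oxidation should give the primary C7 alcohol with all stereocentres retained, both esters being inert to 9-BBN.

Step 11
Reactants: 24 tert-butyl (1S,2R,3S)-3-[(2RS,5S)-1-ethoxy-5-methyl-1-oxo-7-{[tri(propan-2-yl)silyl]oxy}heptan-2-yl]-2-(2-hydroxyethyl)-1,3-dimethylcyclohexane-1-carboxylate (C9 epimers)
Product: 25 tert-butyl (1S,2R,3S)-3-[(2RS,5S)-1-ethoxy-5-methyl-1-oxo-7-{[tri(propan-2-yl)silyl]oxy}heptan-2-yl]-2-(2-iodoethyl)-1,3-dimethylcyclohexane-1-carboxylate (C9 epimers)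
Conditions: I2, PPh3, imidazole, CH2Cl2, 0 °C → rt
Reagents that add atoms: iodine (II)
Why: Appel-type iodination should convert the primary alcohol to the iodide by SN2 displacement at C7 without affecting the esters or the silyl ether.

Step 12
Reactants: 25 tert-butyl (1S,2R,3S)-3-[(2RS,5S)-1-ethoxy-5-methyl-1-oxo-7-{[tri(propan-2-yl)silyl]oxy}heptan-2-yl]-2-(2-iodoethyl)-1,3-dimethylcyclohexane-1-carboxylate (C9 epimers)
Product: 27 tert-butyl (1S,4aS,5RS,8aR)-1,4a-dimethyl-5-[(3S)-3-methyl-5-{[tri(propan-2-yl)silyl]oxy}pentyl]-6-oxodecahydronaphthalene-1-carboxylate (C9 epimers), via alkylsamarium diiodide 26 (not isolated)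
Conditions: SmI2 (2.5 equiv), Fe(dbm)3 (3 mol%, dbm = dibenzoylmethanide), THF, −30 °C → rt
Reagents that add atoms: none
Why: Samarium diiodide-promoted intramolecular nucleophilic acyl substitution (Barbier-type): two single-electron transfers give the C7 alkylsamarium, which should close ring B by attack on the C8 ethyl ester through a six-membered transition state and loss of ethoxide, while the quaternary tert-butyl ester on C4 is too hindered to compete; the ring fusion is already fixed by C5 and C10.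

Step 13
Reactants: 27 tert-butyl (1S,4aS,5RS,8aR)-1,4a-dimethyl-5-[(3S)-3-methyl-5-{[tri(propan-2-yl)silyl]oxy}pentyl]-6-oxodecahydronaphthalene-1-carboxylate (C9 epimers)
Product: 28 tert-butyl (1S,4aS,5R,8aR)-1,4a-dimethyl-5-[(3S)-3-methyl-5-{[tri(propan-2-yl)silyl]oxy}pentyl]-6-oxodecahydronaphthalene-1-carboxylate
Conditions: NaOMe (0.3 equiv), MeOH/THF, rt
Reagents that add atoms: none
Why: Base-mediated enolisation of the C8 ketone should equilibrate C9 to the thermodynamically favoured equatorial (β) side chain with 9α-H, which avoids the syn-axial contacts of the axial epimer.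

Step 14
Reactants: 28 tert-butyl (1S,4aS,5R,8aR)-1,4a-dimethyl-5-[(3S)-3-methyl-5-{[tri(propan-2-yl)silyl]oxy}pentyl]-6-oxodecahydronaphthalene-1-carboxylate
Product: 29 tert-butyl (1S,4aR,5S,8aR)-1,4a-dimethyl-6-methylidene-5-[(3S)-3-methyl-5-{[tri(propan-2-yl)silyl]oxy}pentyl]decahydronaphthalene-1-carboxylate
Conditions: Ph3PCH3Br, KOtBu, toluene, 90 °C
Reagents that add atoms: methyltriphenylphosphonium bromide (C[P+](c1ccccc1)(c1ccccc1)c1ccccc1.[Br-])
Why: Wittig methylenation of the hindered ketone with excess non-stabilised ylide should install C17, and any C9 epimerisation under the basic conditions returns to the same equatorial isomer.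

Step 15
Reactants: 29 tert-butyl (1S,4aR,5S,8aR)-1,4a-dimethyl-6-methylidene-5-[(3S)-3-methyl-5-{[tri(propan-2-yl)silyl]oxy}pentyl]decahydronaphthalene-1-carboxylate
Product: 30 tert-butyl (1S,4aR,5S,8aR)-5-[(3S)-5-hydroxy-3-methylpentyl]-1,4a-dimethyl-6-methylidenedecahydronaphthalene-1-carboxylate
Conditions: Bu4NF, THF, rt
Reagents that add atoms: none
Why: Fluoride-induced desilylation should free the primary C15 alcohol, the tert-butyl ester and the exocyclic alkene being inert.

Step 16
Reactants: 30 tert-butyl (1S,4aR,5S,8aR)-5-[(3S)-5-hydroxy-3-methylpentyl]-1,4a-dimethyl-6-methylidenedecahydronaphthalene-1-carboxylate; 31 stearic acid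
Product: 32 tert-butyl (1S,4aR,5S,8aR)-1,4a-dimethyl-6-methylidene-5-[(3S)-3-methyl-5-(octadecanoyloxy)pentyl]decahydronaphthalene-1-carboxylate
Conditions: EDC·HCl, DMAP (cat.), CH2Cl2, rt
Reagents that add atoms: none
Why: Steglich esterification (carbodiimide activation, DMAP acyl transfer) should acylate the only free hydroxyl group while C19 is still masked.

Step 17
Reactants: 32 tert-butyl (1S,4aR,5S,8aR)-1,4a-dimethyl-6-methylidene-5-[(3S)-3-methyl-5-(octadecanoyloxy)pentyl]decahydronaphthalene-1-carboxylate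
Product: 34 (1S,4aR,5S,8aR)-1,4a-dimethyl-6-methylidene-5-[(3S)-3-methyl-5-(octadecanoyloxy)pentyl]decahydronaphthalene-1-carboxylic acid (CNP0298278.1), via trimethylsilyl ester 33 (not isolated)
Conditions: Me3SiOTf, 2,6-lutidine, CH2Cl2, 0 °C → rt; then pH 5 aqueous buffer
Reagents that add atoms: none
Why: Silyl triflate-mediated cleavage of the tert-butyl ester (O-silylation, loss of the tert-butyl cation as isobutene into the lutidine-buffered medium) and hydrolysis of the silyl ester on work-up should free the C19 acid without protic acid that could shift the 8(17)-alkene or cleave the stearate.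

**Compound list**

1 | 3-ethoxycyclohex-2-en-1-one | CCOC1=CC(=O)CCC1 | starting material
2 | ethyl acetate | CCOC(C)=O | starting material
3 | ethyl lithioacetate | [Li]OC(=C)OCC | intermediate
4 | lithium alkoxide of ethyl 2-(3-ethoxy-1-hydroxycyclohex-2-en-1-yl)acetate (racemic 1,2-adduct) | [Li]OC1(CC(=O)OCC)C=C(OCC)CCC1 | intermediate
5 | ethyl 2-(3-oxocyclohex-1-en-1-yl)acetate | CCOC(=O)CC1=CC(=O)CCC1 | intermediate
6 | dimethylaluminium enolate of ethyl 2-(1-methyl-3-oxocyclohexyl)acetate (C4=C5 enolate, C10 set) | C[Al](C)OC1=C[C@](C)(CCC1)CC(=O)OCC | intermediate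
7 | lithium trimethylaluminate enolate derived from 6 | [Li+].C[Al-](C)(C)OC1=C[C@](C)(CCC1)CC(=O)OCC | intermediate
8 | ethyl 2-[(1R)-1-methyl-3-(trifluoromethanesulfonyloxy)cyclohex-2-en-1-yl]acetate | O=S(=O)(OC1=C[C@](C)(CCC1)CC(=O)OCC)C(F)(F)F | intermediate
9 | mixed anhydride of acetic acid and acid 10 | CC(=O)OC(=O)C1=C[C@](C)(CCC1)CC(=O)OCC | intermediate
10 | (3R)-3-(2-ethoxy-2-oxoethyl)-3-methylcyclohex-1-ene-1-carboxylic acid | OC(=O)C1=C[C@](C)(CCC1)CC(=O)OCC | intermediate
11 | tert-butyl (3R)-3-(2-ethoxy-2-oxoethyl)-3-methylcyclohex-1-ene-1-carboxylate | CC(C)(C)OC(=O)C1=C[C@](C)(CCC1)CC(=O)OCC | intermediate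
12 | (S)-citronellol | CC(C)=CCC[C@H](C)CCO | starting material
13 | {[(3S)-3,7-dimethyloct-6-en-1-yl]oxy}tri(propan-2-yl)silane | CC(C)=CCC[C@H](C)CCO[Si](C(C)C)(C(C)C)C(C)C | intermediate
14 | (4S)-4-methyl-6-{[tri(propan-2-yl)silyl]oxy}hexanoic acid | OC(=O)CC[C@H](C)CCO[Si](C(C)C)(C(C)C)C(C)C | intermediate
15 | {[(3R)-5-iodo-3-methylpentyl]oxy}tri(propan-2-yl)silane | ICC[C@H](C)CCO[Si](C(C)C)(C(C)C)C(C)C | intermediate
16 | lithium enolate of the ethyl ester of 11 (C9=C8 enolate) | CC(C)(C)OC(=O)C1=C[C@](C)(CCC1)C=C(O[Li])OCC | intermediate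
17 | tert-butyl (3S)-3-[(2RS,5S)-1-ethoxy-5-methyl-1-oxo-7-{[tri(propan-2-yl)silyl]oxy}heptan-2-yl]-3-methylcyclohex-1-ene-1-carboxylate (C9 epimers) | CC(C)(C)OC(=O)C1=C[C@](C)(CCC1)C(CC[C@H](C)CCO[Si](C(C)C)(C(C)C)C(C)C)C(=O)OCC | intermediate
18 | vinylmagnesium bromide | C=C[Mg]Br | starting material
19 | iodomethane | CI | starting material
20 | tert-butyl trimethylsilyl ketene acetal of the C5-vinyl adduct (exocyclic C4=C19, C9 epimers) | C=C[C@@H]1[C@](C)(CCCC1=C(OC(C)(C)C)O[Si](C)(C)C)C(CC[C@H](C)CCO[Si](C(C)C)(C(C)C)C(C)C)C(=O)OCC | intermediate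
21 | tetrabutylammonium ester enolate derived from 20 | CCCC[N+](CCCC)(CCCC)CCCC.C=C[C@@H]1[C@](C)(CCCC1=C([O-])OC(C)(C)C)C(CC[C@H](C)CCO[Si](C(C)C)(C(C)C)C(C)C)C(=O)OCC | intermediate
22 | tert-butyl (1S,2R,3S)-2-ethenyl-3-[(2RS,5S)-1-ethoxy-5-methyl-1-oxo-7-{[tri(propan-2-yl)silyl]oxy}heptan-2-yl]-1,3-dimethylcyclohexane-1-carboxylate (C9 epimers) | C=C[C@@H]1[C@](C)(CCC[C@]1(C)C(=O)OC(C)(C)C)C(CC[C@H](C)CCO[Si](C(C)C)(C(C)C)C(C)C)C(=O)OCC | intermediate
23 | B-alkyl-9-borabicyclo[3.3.1]nonane adduct of 22 (boron on C7) | C1CCC2CCCC1B2CC[C@@H]1[C@](C)(CCC[C@]1(C)C(=O)OC(C)(C)C)C(CC[C@H](C)CCO[Si](C(C)C)(C(C)C)C(C)C)C(=O)OCC | intermediate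
24 | tert-butyl (1S,2R,3S)-3-[(2RS,5S)-1-ethoxy-5-methyl-1-oxo-7-{[tri(propan-2-yl)silyl]oxy}heptan-2-yl]-2-(2-hydroxyethyl)-1,3-dimethylcyclohexane-1-carboxylate (C9 epimers) | OCC[C@@H]1[C@](C)(CCC[C@]1(C)C(=O)OC(C)(C)C)C(CC[C@H](C)CCO[Si](C(C)C)(C(C)C)C(C)C)C(=O)OCC | intermediate
25 | tert-butyl (1S,2R,3S)-3-[(2RS,5S)-1-ethoxy-5-methyl-1-oxo-7-{[tri(propan-2-yl)silyl]oxy}heptan-2-yl]-2-(2-iodoethyl)-1,3-dimethylcyclohexane-1-carboxylate (C9 epimers) | ICC[C@@H]1[C@](C)(CCC[C@]1(C)C(=O)OC(C)(C)C)C(CC[C@H](C)CCO[Si](C(C)C)(C(C)C)C(C)C)C(=O)OCC | intermediate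
26 | C7 alkylsamarium diiodide derived from 25 | I[Sm](I)CC[C@@H]1[C@](C)(CCC[C@]1(C)C(=O)OC(C)(C)C)C(CC[C@H](C)CCO[Si](C(C)C)(C(C)C)C(C)C)C(=O)OCC | intermediate
27 | tert-butyl (1S,4aS,5RS,8aR)-1,4a-dimethyl-5-[(3S)-3-methyl-5-{[tri(propan-2-yl)silyl]oxy}pentyl]-6-oxodecahydronaphthalene-1-carboxylate (C9 epimers) | O=C1CC[C@@H]2[C@](C)(CCC[C@]2(C)C(=O)OC(C)(C)C)C1CC[C@H](C)CCO[Si](C(C)C)(C(C)C)C(C)C | intermediate
28 | tert-butyl (1S,4aS,5R,8aR)-1,4a-dimethyl-5-[(3S)-3-methyl-5-{[tri(propan-2-yl)silyl]oxy}pentyl]-6-oxodecahydronaphthalene-1-carboxylate | O=C1CC[C@@H]2[C@](C)(CCC[C@]2(C)C(=O)OC(C)(C)C)[C@H]1CC[C@H](C)CCO[Si](C(C)C)(C(C)C)C(C)C | intermediate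
29 | tert-butyl (1S,4aR,5S,8aR)-1,4a-dimethyl-6-methylidene-5-[(3S)-3-methyl-5-{[tri(propan-2-yl)silyl]oxy}pentyl]decahydronaphthalene-1-carboxylate | C=C1CC[C@@H]2[C@](C)(CCC[C@]2(C)C(=O)OC(C)(C)C)[C@H]1CC[C@H](C)CCO[Si](C(C)C)(C(C)C)C(C)C | intermediate
30 | tert-butyl (1S,4aR,5S,8aR)-5-[(3S)-5-hydroxy-3-methylpentyl]-1,4a-dimethyl-6-methylidenedecahydronaphthalene-1-carboxylate | C=C1CC[C@@H]2[C@](C)(CCC[C@]2(C)C(=O)OC(C)(C)C)[C@H]1CC[C@H](C)CCO | intermediate
31 | stearic acid (octadecanoic acid) | CCCCCCCCCCCCCCCCCC(=O)O | starting material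
32 | tert-butyl (1S,4aR,5S,8aR)-1,4a-dimethyl-6-methylidene-5-[(3S)-3-methyl-5-(octadecanoyloxy)pentyl]decahydronaphthalene-1-carboxylate | C=C1CC[C@@H]2[C@](C)(CCC[C@]2(C)C(=O)OC(C)(C)C)[C@H]1CC[C@H](C)CCOC(=O)CCCCCCCCCCCCCCCCC | intermediate
33 | trimethylsilyl ester of 34 | C=C1CC[C@@H]2[C@](C)(CCC[C@]2(C)C(=O)O[Si](C)(C)C)[C@H]1CC[C@H](C)CCOC(=O)CCCCCCCCCCCCCCCCC | intermediate
34 | (1S,4aR,5S,8aR)-1,4a-dimethyl-6-methylidene-5-[(3S)-3-methyl-5-(octadecanoyloxy)pentyl]decahydronaphthalene-1-carboxylic acid (CNP0298278.1) | C=C1CC[C@@H]2[C@](C)(CCC[C@]2(C)C(=O)O)[C@H]1CC[C@H](C)CCOC(=O)CCCCCCCCCCCCCCCCC | target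

**Step count and risks**

Total steps: 17. Longest linear sequence: 14 (steps 1–4 and 8–17); the side-chain branch (steps 5–7) joins at step 8.

Steps most likely to fail:

1. Step 9 (key step). The crowded naked enolate may be protonated by C9–H or may attack the C8 ester before it is methylated. The facial bias of the methylation on the flexible monocycle may also be low. Fallback: set out from 17, run only the copper-catalysed vinyl addition and hydrolyse silyl ketene acetal 20 with dilute acid to the C4-unmethylated vinyl adduct F1. Carry it through the operations of steps 10–14 to the primary alcohol F2, the iodide F3, the decalone F4, the C9-equilibrated decalone F5 and the 8(17)-alkene F6, whose only acidic site is C4–H. Deprotonation with LiN(iPr)2 (THF, −78 °C) and methylation with iodomethane on the rigid trans-decalin, where the axial C20 methyl blocks the β-face, should place C18 α, and the route is rejoined at 29.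

2. Step 12. The alkylsamarium may be protonated (simple loss of iodine) or may fail to add to the hindered C8 ester. Fallback: set out from 25 and displace iodide with PhSO2Na in DMF to give the sulfone F7. LiN(iPr)2 (2.2 equiv) forms the α-sulfonyl carbanion at the accessible C7, and a Claisen-type (Dieckmann-like) acylation at the C8 ester should give the cyclic β-keto sulfone F8. Reductive desulfonylation with Al(Hg) in wet THF rejoins the route at 27.

3. Step 2. Triflyl transfer to the aluminium enolate may be slow, or MeLi may attack the ethyl ester, so that the regiodefined enolate is lost as the saturated ketone on work-up. Fallback: set out from 5, run the same conjugate addition and quench it with Me3SiOTf to isolate the trimethylsilyl enol ether F9. CsF and PhNTf2 in 1,2-dimethoxyethane then convert it into the enol triflate without any organolithium, rejoining the route at 8.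

Further compounds
F1 | step 9 | tert-butyl 2-ethenyl-3-[1-ethoxy-5-methyl-1-oxo-7-(triisopropylsilyloxy)heptan-2-yl]-3-methylcyclohexane-1-carboxylate (C5, C10, C13 as in 22; C4 and C9 epimers) | C=C[C@@H]1[C@](C)(CCCC1C(=O)OC(C)(C)C)C(CC[C@H](C)CCO[Si](C(C)C)(C(C)C)C(C)C)C(=O)OCC
F2 | step 9 | 2-(2-hydroxyethyl) analogue of F1 (primary C7 alcohol) | OCC[C@@H]1[C@](C)(CCCC1C(=O)OC(C)(C)C)C(CC[C@H](C)CCO[Si](C(C)C)(C(C)C)C(C)C)C(=O)OCC
F3 | step 9 | 2-(2-iodoethyl) analogue of F1 (C7 iodide) | ICC[C@@H]1[C@](C)(CCCC1C(=O)OC(C)(C)C)C(CC[C@H](C)CCO[Si](C(C)C)(C(C)C)C(C)C)C(=O)OCC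
F4 | step 9 | tert-butyl 4a-methyl-5-[(3S)-3-methyl-5-(triisopropylsilyloxy)pentyl]-6-oxodecahydronaphthalene-1-carboxylate (trans-fused; C4 and C9 epimers) | O=C1CC[C@@H]2[C@](C)(CCCC2C(=O)OC(C)(C)C)C1CC[C@H](C)CCO[Si](C(C)C)(C(C)C)C(C)C
F5 | step 9 | C9-equilibrated decalone (9α-H, C4 epimers) | O=C1CC[C@@H]2[C@](C)(CCCC2C(=O)OC(C)(C)C)[C@H]1CC[C@H](C)CCO[Si](C(C)C)(C(C)C)C(C)C
F6 | step 9 | 6-methylidene analogue of F5 (18-nor analogue of 29, C4 epimers) | C=C1CC[C@@H]2[C@](C)(CCCC2C(=O)OC(C)(C)C)[C@H]1CC[C@H](C)CCO[Si](C(C)C)(C(C)C)C(C)C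
F7 | step 12 | 2-[2-(phenylsulfonyl)ethyl] analogue of 25 (C7 sulfone, C9 epimers) | O=S(=O)(CC[C@@H]1[C@](C)(CCC[C@]1(C)C(=O)OC(C)(C)C)C(CC[C@H](C)CCO[Si](C(C)C)(C(C)C)C(C)C)C(=O)OCC)c1ccccc1
F8 | step 12 | 7-(phenylsulfonyl) derivative of decalone 27 (β-keto sulfone, C7 and C9 epimers) | O=C1C(S(=O)(=O)c2ccccc2)C[C@@H]2[C@](C)(CCC[C@]2(C)C(=O)OC(C)(C)C)C1CC[C@H](C)CCO[Si](C(C)C)(C(C)C)C(C)C
F9 | step 2 | ethyl 2-[(1R)-1-methyl-3-(trimethylsilyloxy)cyclohex-2-en-1-yl]acetate | C[Si](C)(C)OC1=C[C@](C)(CCC1)CC(=O)OCC
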